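**Plan**

1. Retrosynthesis (azulene numbering of the target: C3 carbinol with isopropyl, C3a–H, C4–O, C5=C6–Me, C7=O, C8H2, C8a–Me): cut the C4–O ester bond, then the C4–H bond (C4 ketone), then read the cyclohept-5-ene-4,7-dione as a 2-methylhydroquinone ring with one extra carbon, C8a, inserted between two adjacent ring carbons, and cut C8a–C8 and C8a–C3a.
2. Feature that allows this: oxygen at C4 and C7 flanks the C5=C6(Me) alkene, C8 is CH2 and C3a is CH, so hydrolysis of a 4,7-dimethoxycycloheptatriene gives exactly this ring; the arene is 2,5-dimethoxy-4-methylphenyl and C3 is its benzylic carbon.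
3. Forward order: aryl isopropyl ketone, tertiary homoallylic alcohol (C3), alpha-methyl diazo ketone side chain (C1 ketone as helper); one step then closes the five-membered ring and turns the benzene ring into the seven-membered ring; the C1 oxygen is removed, both enol ethers are hydrolysed, C4 is reduced and esterified.
4. Stereochemistry: C3 from a catalytic enantioselective allylboration; C8a from C3 (allylic strain in the carbene addition); C3a by equilibration next to the C4 ketone; C4 by hydroxyl-directed hydride delivery from the C3 hydroxyl (1,3-anti).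

Key step: step 7

Assumption: in step 2 the diol catalyst is taken to tell the aryl group (large) from isopropyl as it tells aryl from methyl; the antipode that then sends allyl to the Si face is used.

Remark: bicyclic compounds carry the azulene numbering of the target. The C3 descriptor reads S in 16 and 17, and the C3a descriptor reads R in 19, only because neighbouring atoms change CIP rank; no bond at these centres changes.

**Route**

Step 1
Reactants: 1 1-bromo-2,5-dimethoxy-4-methylbenzene; 2 N-methoxy-N,2-dimethylpropanamide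
Product: 4 1-(2,5-dimethoxy-4-methylphenyl)-2-methylpropan-1-one, via aryllithium 3 (not isolated)
Conditions: nBuLi, THF, −78 °C; then 2, −78 to 0 °C; aq. NH4Cl
Reagents that add atoms: none
Why: Bromine–lithium exchange and acylation of the aryllithium by the N-methoxy-N-methylamide should stop at the ketone because the chelated tetrahedral adduct survives until work-up (Weinreb ketone synthesis); no stereocentre is formed.

Step 2
Reactants: 4 1-(2,5-dimethoxy-4-methylphenyl)-2-methylpropan-1-one
Product: 5 (3R)-3-(2,5-dimethoxy-4-methylphenyl)-2-methylhex-5-en-3-ol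
Conditions: allyldiisopropoxyborane, 3,3'-dibromo-1,1'-bi-2-naphthol (15 mol %, the antipode that gives (R)-5), PhCF3/toluene 3:1, −35 °C; aqueous work-up
Reagents that add atoms: allyldiisopropoxyborane, C=CCB(OC(C)C)OC(C)C
Why: Chiral-diol-catalysed asymmetric allylboration of a ketone transfers the allyl group through a closed six-membered transition state to the Si face of the carbonyl group, which should set the (R)-carbinol centre from which all other stereocentres derive.

Step 3
Reactants: 5 (3R)-3-(2,5-dimethoxy-4-methylphenyl)-2-methylhex-5-en-3-ol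
Product: 6 triethyl{[(3R)-3-(2,5-dimethoxy-4-methylphenyl)-2-methylhex-5-en-3-yl]oxy}silane
Conditions: Et3SiOTf, 2,6-lutidine, CH2Cl2, 0 °C
Reagents that add atoms: triethylsilyl trifluoromethanesulfonate, CC[Si](CC)(CC)OS(=O)(=O)C(F)(F)F
Why: A silyl triflate silylates even a hindered tertiary alcohol, and the ether later blocks O–H insertion of the carbenoid and retro-aldol cleavage of the beta-oxy ketones.

Step 4
Reactants: 6 triethyl{[(3R)-3-(2,5-dimethoxy-4-methylphenyl)-2-methylhex-5-en-3-yl]oxy}silane
Product: 7 (4R)-4-(2,5-dimethoxy-4-methylphenyl)-5-methyl-4-[(triethylsilyl)oxy]hexan-2-one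
Conditions: PdCl2 (10 mol %), CuCl, O2 (1 atm), DMF/H2O 7:1, 23 °C
Reagents that add atoms: water, O
Why: Tsuji–Wacker oxidation of the terminal alkene by Markovnikov hydroxypalladation should give the methyl ketone and leave the arene and the silyl ether untouched.

Step 5
Reactants: 7 (4R)-4-(2,5-dimethoxy-4-methylphenyl)-5-methyl-4-[(triethylsilyl)oxy]hexan-2-one
Product: 9 (5R)-5-(2,5-dimethoxy-4-methylphenyl)-6-methyl-5-[(triethylsilyl)oxy]heptan-3-one, via lithium enolate 8 (not isolated)
Conditions: LiN(iPr)2, THF, −78 °C; MeI, −78 to −40 °C; aq. NH4Cl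
Reagents that add atoms: iodomethane, CI
Why: Kinetic deprotonation should occur at the unhindered methyl group (the other alpha-CH2 is neopentyl), so enolate C-methylation gives the ethyl ketone and no enolate is formed toward the beta-siloxy carbon.

Step 6
Reactants: 9 (5R)-5-(2,5-dimethoxy-4-methylphenyl)-6-methyl-5-[(triethylsilyl)oxy]heptan-3-one
Product: 12 (5R)-2-diazo-5-(2,5-dimethoxy-4-methylphenyl)-6-methyl-5-[(triethylsilyl)oxy]heptan-3-one, via lithium enolate 10 (not isolated), via trifluoroacetyl diketone 11 (not isolated)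
Conditions: LiN(SiMe3)2, THF, −78 °C; CF3CO2CH2CF3; aq. NH4Cl; then MsN3, Et3N, H2O (1 equiv), MeCN, 23 °C
Reagents that add atoms: methanesulfonyl azide, CS(=O)(=O)N=[N+]=[N-] (the two diazo nitrogens); 2,2,2-trifluoroethyl trifluoroacetate, O=C(OCC(F)(F)F)C(F)(F)F (trifluoroacetyl group held only by 11)
Why: Detrifluoroacetylative diazo transfer (a Regitz-type diazo transfer) should work because the kinetic enolate of the ethyl CH2 is trifluoroacetylated and the resulting 1,3-diketone takes the diazo group from the sulfonyl azide with loss of the trifluoroacetyl group.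

Step 7
Reactants: 12 (5R)-2-diazo-5-(2,5-dimethoxy-4-methylphenyl)-6-methyl-5-[(triethylsilyl)oxy]heptan-3-one
Product: 14 (3R,8aR)-4,7-dimethoxy-6,8a-dimethyl-3-(propan-2-yl)-3-[(triethylsilyl)oxy]-3,8a-dihydroazulen-1(2H)-one, via norcaradiene 13 (not isolated)
Conditions: Rh2(OAc)4 (1 mol %), CH2Cl2, 40 °C, slow addition of 12; product kept free of acid and used at once
Reagents that add atoms: none
Why: Rh2(OAc)4 turns the diazo ketone into an electrophilic rhodium carbenoid at C8a that adds to the ipso/ortho bond C3a–C8 of the electron-rich arene to give norcaradiene 13, whose C3a–C8 bond then opens by a thermal six-electron disrotatory electrocyclic reaction to the cycloheptatriene. The closest known reaction type is the intramolecular Buchner reaction of 1-diazo-4-arylbutan-2-ones and their alpha-methyl homologues, which gives 3,8a-dihydroazulen-1(2H)-ones. The cyclopentanone ring closes by the bond from C8a to the ipso carbon C3a across a three-atom tether (five-membered), the cyclopropane closes by the bond from C8a to the ortho carbon C8, and the seven-membered ring is not closed but made by opening of the six-membered ring. The new quaternary centre C8a is controlled by C3: allylic 1,3-strain with the ortho methoxy group should hold the small siloxy oxygen in the arene plane and the isopropyl group on the face away from the tether, so that C8 ends cis to isopropyl and the C8a methyl group cis to oxygen. The step needs chemoselectivity for arene addition over 1,2-hydride shift from the methyl group, insertion into the isopropyl C–H bond and oxonium ylide formation, which the electron-rich ring, the five-membered transition state and the hindered, weakly basic silyl ether should secure. It also needs attack at the ortho C–H carbon and not at the methoxy-bearing one, which the free position, activated by the neighbouring C7 methoxy group, should secure.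

Step 8
Reactants: 14 (3R,8aR)-4,7-dimethoxy-6,8a-dimethyl-3-(propan-2-yl)-3-[(triethylsilyl)oxy]-3,8a-dihydroazulen-1(2H)-one
Product: 16 (3S,8aR)-4,7-dimethoxy-6,8a-dimethyl-3-(propan-2-yl)-3-[(triethylsilyl)oxy]-3,8a-dihydroazulen-1-yl trifluoromethanesulfonate, via potassium enolate 15 (not isolated)
Conditions: KN(SiMe3)2, THF, −78 °C; PhNTf2, −78 to −40 °C; aq. NH4Cl
Reagents that add atoms: N-phenylbis(trifluoromethanesulfonimide), O=S(=O)(N(c1ccccc1)S(=O)(=O)C(F)(F)F)C(F)(F)F
Why: The ketone can enolise only toward C2, and trapping the potassium enolate as the enol triflate at −78 °C should outrun beta-elimination of the C3 siloxy group.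

Step 9
Reactants: 16 (3S,8aR)-4,7-dimethoxy-6,8a-dimethyl-3-(propan-2-yl)-3-[(triethylsilyl)oxy]-3,8a-dihydroazulen-1-yl trifluoromethanesulfonate
Product: 17 triethyl{[(3S,8aR)-4,7-dimethoxy-6,8a-dimethyl-3-(propan-2-yl)-3,8a-dihydroazulen-3-yl]oxy}silane
Conditions: Pd(OAc)2 (5 mol %), PPh3 (10 mol %), nBu3N, HCO2H, DMF, 60 °C
Reagents that add atoms: none
Why: Palladium-catalysed formate reduction of an enol triflate (oxidative addition, formate exchange, loss of CO2, reductive elimination) removes the helper oxygen at C1 without a cation or radical next to C8a, either of which could trigger a 1,2-vinyl shift.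

Step 10
Reactants: 17 triethyl{[(3S,8aR)-4,7-dimethoxy-6,8a-dimethyl-3-(propan-2-yl)-3,8a-dihydroazulen-3-yl]oxy}silane
Product: 18 triethyl{[(3R,8aR)-4,7-dimethoxy-6,8a-dimethyl-3-(propan-2-yl)-1,2,3,8a-tetrahydroazulen-3-yl]oxy}silane
Conditions: 2-nitrobenzenesulfonyl hydrazide, Et3N, CH2Cl2, 23 °C
Reagents that add atoms: none
Why: Diimide made in the flask transfers H2 in a concerted syn fashion to the cis-disubstituted cyclopentene much faster than to the tri- and tetrasubstituted enol ether bonds of the triene, and it takes the C3 oxygen out of its doubly allylic position before acid is used.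

Step 11
Reactants: 18 triethyl{[(3R,8aR)-4,7-dimethoxy-6,8a-dimethyl-3-(propan-2-yl)-1,2,3,8a-tetrahydroazulen-3-yl]oxy}silane
Product: 19 (3R,3aR,8aR)-3-hydroxy-6,8a-dimethyl-3-(propan-2-yl)-1,2,3,3a,8,8a-hexahydroazulene-4,7-dione
Conditions: 48 % aq. HF, MeCN, 0 to 23 °C
Reagents that add atoms: water, O
Why: Mild aqueous acid should hydrolyse both enol ethers by C-protonation at C8 and C3a while fluoride cleaves the silyl ether, and C3a, alpha to the C4 ketone, should settle through the enol in the trans-fused form, where the C4 carbonyl is anti to isopropyl and hydrogen-bonded to the C3 hydroxyl.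

Step 12
Reactants: 19 (3R,3aR,8aR)-3-hydroxy-6,8a-dimethyl-3-(propan-2-yl)-1,2,3,3a,8,8a-hexahydroazulene-4,7-dione
Product: 20 (3R,3aS,4S,8aR)-3,4-dihydroxy-6,8a-dimethyl-3-(propan-2-yl)-2,3,3a,4,8,8a-hexahydroazulen-7(1H)-one
Conditions: Me4NBH(OAc)3, MeCN/AcOH 1:1, −30 °C
Reagents that add atoms: none
Why: In the Evans–Saksena reduction the C3 hydroxyl binds boron and hydride is delivered inside the molecule to C4 from the side of that oxygen, which should give the 1,3-anti diol; the C7 ketone has no hydroxyl within reach and should stay.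

Step 13
Reactants: 20 (3R,3aS,4S,8aR)-3,4-dihydroxy-6,8a-dimethyl-3-(propan-2-yl)-2,3,3a,4,8,8a-hexahydroazulen-7(1H)-one; 21 (2E)-3-[4-(acetyloxy)phenyl]prop-2-enoic acid
Product: 22 (3R,3aS,4S,8aR)-3-hydroxy-6,8a-dimethyl-7-oxo-3-(propan-2-yl)-1,2,3,3a,4,7,8,8a-octahydroazulen-4-yl (2E)-3-[4-(acetyloxy)phenyl]prop-2-enoate
Conditions: EDC·HCl, DMAP (0.2 equiv), CH2Cl2, 0 to 23 °C
Reagents that add atoms: none
Why: Steglich esterification should acylate the secondary allylic hydroxyl with retention, while the tertiary hydroxyl is too hindered to react.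

Step 14
Reactants: 22 (3R,3aS,4S,8aR)-3-hydroxy-6,8a-dimethyl-7-oxo-3-(propan-2-yl)-1,2,3,3a,4,7,8,8a-octahydroazulen-4-yl (2E)-3-[4-(acetyloxy)phenyl]prop-2-enoate
Product: 23 (3R,3aS,4S,8aR)-3-hydroxy-6,8a-dimethyl-7-oxo-3-(propan-2-yl)-1,2,3,3a,4,7,8,8a-octahydroazulen-4-yl (2E)-3-(4-hydroxyphenyl)prop-2-enoate
Conditions: K2CO3 (0.2 equiv), MeOH, 0 °C
Reagents that add atoms: none
Why: Methanolysis should cleave the aryl acetate, which is far more electrophilic than the alkyl cinnamate, and free the phenol.

**Compound list**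

1 | 1-bromo-2,5-dimethoxy-4-methylbenzene | COc1cc(C)c(OC)cc1Br | starting material
2 | N-methoxy-N,2-dimethylpropanamide | CC(C)C(=O)N(C)OC | starting material
3 | (2,5-dimethoxy-4-methylphenyl)lithium | [Li]c1cc(OC)c(C)cc1OC | intermediate (not isolated)
4 | 1-(2,5-dimethoxy-4-methylphenyl)-2-methylpropan-1-one | CC(C)C(=O)c1cc(OC)c(C)cc1OC | intermediate
5 | (3R)-3-(2,5-dimethoxy-4-methylphenyl)-2-methylhex-5-en-3-ol | CC(C)[C@](O)(CC=C)c1cc(OC)c(C)cc1OC | intermediate
6 | triethyl{[(3R)-3-(2,5-dimethoxy-4-methylphenyl)-2-methylhex-5-en-3-yl]oxy}silane | CC(C)[C@](O[Si](CC)(CC)CC)(CC=C)c1cc(OC)c(C)cc1OC | intermediate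
7 | (4R)-4-(2,5-dimethoxy-4-methylphenyl)-5-methyl-4-[(triethylsilyl)oxy]hexan-2-one | CC(C)[C@](O[Si](CC)(CC)CC)(CC(C)=O)c1cc(OC)c(C)cc1OC | intermediate
8 | lithium enolate of 7 at the methyl group (lithium (4R)-4-aryl-5-methyl-4-[(triethylsilyl)oxy]hex-1-en-2-olate) | CC(C)[C@](O[Si](CC)(CC)CC)(CC(=C)O[Li])c1cc(OC)c(C)cc1OC | intermediate (not isolated)
9 | (5R)-5-(2,5-dimethoxy-4-methylphenyl)-6-methyl-5-[(triethylsilyl)oxy]heptan-3-one | CC(C)[C@](O[Si](CC)(CC)CC)(CC(=O)CC)c1cc(OC)c(C)cc1OC | intermediate
10 | lithium enolate of 9 toward the ethyl group (lithium (5R)-5-aryl-6-methyl-5-[(triethylsilyl)oxy]hept-2-en-3-olate) | CC(C)[C@](O[Si](CC)(CC)CC)(CC(O[Li])=CC)c1cc(OC)c(C)cc1OC | intermediate (not isolated)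
11 | (6R)-6-(2,5-dimethoxy-4-methylphenyl)-1,1,1-trifluoro-3,7-dimethyl-6-[(triethylsilyl)oxy]octane-2,4-dione (C3 epimers) | CC(C)[C@](O[Si](CC)(CC)CC)(CC(=O)C(C)C(=O)C(F)(F)F)c1cc(OC)c(C)cc1OC | intermediate (not isolated)
12 | (5R)-2-diazo-5-(2,5-dimethoxy-4-methylphenyl)-6-methyl-5-[(triethylsilyl)oxy]heptan-3-one | CC(C)[C@](O[Si](CC)(CC)CC)(CC(=O)C(C)=[N+]=[N-])c1cc(OC)c(C)cc1OC | intermediate
13 | norcaradiene valence isomer of 14 (cyclopropane formed by C8a, C3a and C8; C8 cis to isopropyl, C8a methyl cis to the siloxy group) | CC(C)[C@]1(O[Si](CC)(CC)CC)CC(=O)[C@]2(C)[C@H]3C(OC)=C(C)C=C(OC)[C@@]123 | intermediate (not isolated)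
14 | (3R,8aR)-4,7-dimethoxy-6,8a-dimethyl-3-(propan-2-yl)-3-[(triethylsilyl)oxy]-3,8a-dihydroazulen-1(2H)-one | CC1=CC(OC)=C2[C@](C)(C(=O)C[C@@]2(O[Si](CC)(CC)CC)C(C)C)C=C1OC | intermediate
15 | potassium enolate of 14 (C1=C2 enolate) | CC1=CC(OC)=C2[C@](C)(C(O[K])=C[C@@]2(O[Si](CC)(CC)CC)C(C)C)C=C1OC | intermediate (not isolated)
16 | (3S,8aR)-4,7-dimethoxy-6,8a-dimethyl-3-(propan-2-yl)-3-[(triethylsilyl)oxy]-3,8a-dihydroazulen-1-yl trifluoromethanesulfonate | CC1=CC(OC)=C2[C@](C)(C(OS(=O)(=O)C(F)(F)F)=C[C@@]2(O[Si](CC)(CC)CC)C(C)C)C=C1OC | intermediate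
17 | triethyl{[(3S,8aR)-4,7-dimethoxy-6,8a-dimethyl-3-(propan-2-yl)-3,8a-dihydroazulen-3-yl]oxy}silane | CC1=CC(OC)=C2[C@](C)(C=C[C@@]2(O[Si](CC)(CC)CC)C(C)C)C=C1OC | intermediate
18 | triethyl{[(3R,8aR)-4,7-dimethoxy-6,8a-dimethyl-3-(propan-2-yl)-1,2,3,8a-tetrahydroazulen-3-yl]oxy}silane | CC1=CC(OC)=C2[C@](C)(CC[C@@]2(O[Si](CC)(CC)CC)C(C)C)C=C1OC | intermediate
19 | (3R,3aR,8aR)-3-hydroxy-6,8a-dimethyl-3-(propan-2-yl)-1,2,3,3a,8,8a-hexahydroazulene-4,7-dione | CC1=CC(=O)[C@@H]2[C@](C)(CC[C@@]2(O)C(C)C)CC1=O | intermediate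
20 | (3R,3aS,4S,8aR)-3,4-dihydroxy-6,8a-dimethyl-3-(propan-2-yl)-2,3,3a,4,8,8a-hexahydroazulen-7(1H)-one | CC1=C[C@H](O)[C@@H]2[C@](C)(CC[C@@]2(O)C(C)C)CC1=O | intermediate
21 | (2E)-3-[4-(acetyloxy)phenyl]prop-2-enoic acid | CC(=O)Oc1ccc(/C=C/C(=O)O)cc1 | starting material
22 | (3R,3aS,4S,8aR)-3-hydroxy-6,8a-dimethyl-7-oxo-3-(propan-2-yl)-1,2,3,3a,4,7,8,8a-octahydroazulen-4-yl (2E)-3-[4-(acetyloxy)phenyl]prop-2-enoate | CC1=C[C@H](OC(=O)/C=C/c2ccc(OC(C)=O)cc2)[C@@H]2[C@](C)(CC[C@@]2(O)C(C)C)CC1=O | intermediate
23 | (3R,3aS,4S,8aR)-3-hydroxy-6,8a-dimethyl-7-oxo-3-(propan-2-yl)-1,2,3,3a,4,7,8,8a-octahydroazulen-4-yl (2E)-3-(4-hydroxyphenyl)prop-2-enoate | CC1=C[C@H](OC(=O)/C=C/c2ccc(O)cc2)[C@@H]2[C@](C)(CC[C@@]2(O)C(C)C)CC1=O | target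

**Count and risks**

Total step count: 14. Longest linear sequence: 14 steps (1 to 23); acid 21 is used as bought.

Steps most likely to fail:

1. Step 7. The carbenoid addition may lose facial control (isopropyl, not the siloxy oxygen, eclipsing the ortho methoxy group), or the carbenoid may be diverted into a 1,2-hydride shift or aromatic substitution. The fallback sets out from methyl ketone 7 and comes back at 14; it moves the setting of C8a from the carbene addition to an enolate alkylation. The same detrifluoroacetylative diazo transfer (LiN(SiMe3)2; CF3CO2CH2CF3; MsN3, Et3N) would pass through trifluoroacetyl diketone F1 to the terminal diazo ketone F2. This is the substrate class on which the intramolecular Buchner reaction is best known, and it has no hydrogen for the 1,2-shift. Rh2(OAc)4 would give the 8a-unsubstituted azulenone F3, whose C8a configuration does not matter. KOtBu in THF at −78 °C would remove the doubly vinylogous C8a proton, and iodomethane should alkylate the planar extended enolate at C8a on the face away from the isopropyl group, which gives 14.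

2. Step 2. The catalyst may discriminate poorly between the ortho-substituted aryl group and the isopropyl group, so the enantioselectivity may be low, and addition to the hindered ketone may be slow. The fallback sets out from ketone 4 and comes back at 5; it replaces face selection at the ketone by a stereospecific substitution. Corey–Bakshi–Shibata reduction (BH3·SMe2, methyl oxazaborolidine, whichever enantiomer leads to the 1R alcohol) would give (1R)-1-(2,5-dimethoxy-4-methylphenyl)-2-methylpropan-1-ol F4. NaH and N,N-diisopropylcarbamoyl chloride would convert it into the carbamate F5. Lithiation with sBuLi in Et2O at −78 °C (retention) and addition of allylboronic acid pinacol ester would give, after stereospecific 1,2-migration, the tertiary boronic ester F6 (not isolated). NaOH/H2O2 would oxidise it to 5; overall the allyl group takes the place of hydrogen with retention (lithiation–borylation).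

3. Step 11. Acid may remove the tertiary oxygen at C3 (ionisation assisted by the enol ether, or dehydration of the aldol once it is free), and equilibration at C3a may be incomplete. The fallback sets out from 18 and comes back at 19; it separates the acid-mediated events from the release of the hydroxyl group. Oxalic acid on wet silica gel in CH2Cl2 would hydrolyse only the two enol ethers and let C3a equilibrate through the enol, giving the silyl-protected diketone F7. Buffered HF·pyridine in THF at 0 °C would then free the hydroxyl group and give 19, so the free aldol never meets acid.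

Further compounds
F1 | step 7 | (6R)-6-(2,5-dimethoxy-4-methylphenyl)-1,1,1-trifluoro-7-methyl-6-[(triethylsilyl)oxy]octane-2,4-dione | CC(C)[C@](O[Si](CC)(CC)CC)(CC(=O)CC(=O)C(F)(F)F)c1cc(OC)c(C)cc1OC
F2 | step 7 | (4R)-1-diazo-4-(2,5-dimethoxy-4-methylphenyl)-5-methyl-4-[(triethylsilyl)oxy]hexan-2-one | CC(C)[C@](O[Si](CC)(CC)CC)(CC(=O)C=[N+]=[N-])c1cc(OC)c(C)cc1OC
F3 | step 7 | (3R,8aR)-4,7-dimethoxy-6-methyl-3-(propan-2-yl)-3-[(triethylsilyl)oxy]-3,8a-dihydroazulen-1(2H)-one (expected major C8a epimer drawn) | CC1=CC(OC)=C2[C@H](C(=O)C[C@@]2(O[Si](CC)(CC)CC)C(C)C)C=C1OC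
F4 | step 2 | (1R)-1-(2,5-dimethoxy-4-methylphenyl)-2-methylpropan-1-ol | CC(C)[C@@H](O)c1cc(OC)c(C)cc1OC
F5 | step 2 | (1R)-1-(2,5-dimethoxy-4-methylphenyl)-2-methylpropyl N,N-di(propan-2-yl)carbamate | CC(C)[C@@H](OC(=O)N(C(C)C)C(C)C)c1cc(OC)c(C)cc1OC
F6 | step 2 | 2-[(3S)-3-(2,5-dimethoxy-4-methylphenyl)-2-methylhex-5-en-3-yl]-4,4,5,5-tetramethyl-1,3,2-dioxaborolane | CC(C)[C@](B1OC(C)(C)C(C)(C)O1)(CC=C)c1cc(OC)c(C)cc1OC
F7 | step 11 | (3R,3aR,8aR)-6,8a-dimethyl-3-(propan-2-yl)-3-[(triethylsilyl)oxy]-1,2,3,3a,8,8a-hexahydroazulene-4,7-dione | CC1=CC(=O)[C@@H]2[C@](C)(CC[C@@]2(O[Si](CC)(CC)CC)C(C)C)CC1=O
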